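Atom labels follow lignan usage. C7–C9 is the guaiacyl C3 unit, C7'–C9' the central syringyl C3 unit, and C7''–C9'' the glycerol side chain.

## Analysis of the target

- The target is a sesquineolignan. Its core is a cis-fused 3,7-dioxabicyclo[3.3.0]octane (7,9':7',9-diepoxylignan) with a guaiacyl group on C7 and a syringyl group on C7'. The syringyl 4-oxygen is bound to C8'' of a syringylglycerol chain.
- The descriptors read from the structure are 7R,8S,8'S,7'S in the core and 7''R,8''R in the chain.
- H8 and H8' are cis and mark the convex face. The guaiacyl group lies on that face (exo, H7/H8 trans) and the syringyl group lies in the fold (endo, H7'/H8' cis). The core therefore belongs to the epi series, and C7' is the less stable epimer.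
- The chain is threo, which is syn in the zigzag drawing, and it is too far from the core for any substrate control.
- The sensitive groups are two free phenols para to benzylic C–O bonds (quinone methide formation), three electron-rich benzylic C–O bonds that ionise in acid and cleave on over-hydrogenation, and C7' itself, which acid equilibrates towards the exo,exo isomer.
- The difficulty is the lack of symmetry. Two different aryl groups sit in two different orientations on four contiguous centres, so dimerisation logic fails. One centre has to be set kinetically, and three phenolic oxygens must be told apart.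
- The strategy rests on ring C7'–O–C9–C8–C8'. C9 is a plain methylene between O and C8, and C7'/C8' carry cis hydrogens, so the ring can come from a C7'=C8' enol ether by syn hydrogenation. That enol ether is a constitutional isomer of a cyclopropane C8–C9–C8' that bears the syringoyl carbonyl carbon (C7') on C8'.
- With C9' held at the lactone level, the second ring supplies the second acceptor that such a cyclopropane needs.

## Retrosynthetic reasoning

**27 ⇒ 26.** Both free phenols are unmasked last from one kind of silyl ether. No phenol para to a benzylic C–O bond then has to pass through base, Lewis acid or oxidant. The forward step cleaves two O–Si bonds and nothing else.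

**26 ⇒ 25 ⇒ 21 + 23.** The C7''–C8'' bond is cut. A boron-mediated syn glycolate aldol between imide 21 and aldehyde 23 makes this bond and both chain stereocentres in one reagent-controlled event. This suits a remote stereodiad that the core cannot influence. The imide carbonyl becomes C9'' on reductive removal of the auxiliary (25 to 26). Cutting the aryl ether O–C8'' at the stage of the finished chain would instead require substitution at a secondary carbon next to a benzylic carbinol.

**21 ⇒ 17 + 20, 20 ⇒ 18 + 19.** The aryl ether is cut while C8'' is still an unsubstituted methylene. The forward reaction is a simple displacement of bromide from 20 by the one free phenol of 17. This requires the central syringyl oxygen to be the only unmasked phenol at that point.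

**17 ⇒ 16 ⇒ 15.** C9' is raised from methylene to lactone carbonyl. No bond is cut. The carbonyl gained activates everything that precedes it and is removed in two reductive operations through lactol 16.

**15 ⇒ 14.** The C7'–H and C8'–H bonds are removed to give the tetrasubstituted enol ether 14. Two stereocentres, one of them the contra-thermodynamic C7', are reduced to one question of facial selectivity on a folded bicycle. C8 answers that question, because only one face leads to a cis ring fusion. The benzyl ether on the syringyl oxygen is planned to fall in the same operation, which delivers the single free phenol needed above.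

**14 ⇒ 12 (through 13).** O–C9 is cut and C9–C8' is reconnected, which turns the dihydrofuran into acyl cyclopropane 12. The cut is made here because 12 contains every atom of the ring, carries both acceptors on C8', and offers an unhindered primary carbon to a catalytic soft nucleophile. The forward reaction must open the three-membered ring at C9 only and close through the ketone oxygen only.

**12 ⇒ 11 ⇒ 10.** C8'–C8 and C8'–C9 are cut together. An intramolecular carbene addition of diazo ester 11 to its own vinyl group builds the lactone and the cyclopropane at once. It relays the C7 configuration to C8 and C8'. Diazo transfer links 11 to β-keto ester 10.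

**10 ⇒ 5 + 9.** The ester C–O bond is cut between the acyl carbon and the oxygen. The C7–O bond of alcohol 5 is never broken, and the two aromatic halves stay separate until this point.

**Roots.**
- Alcohol 5 comes from racemic 4 by kinetic resolution through asymmetric epoxidation. 4 comes from aldehyde 2 and 3, and 2 from 1.
- Keto ester 9 comes from ketone 7 and 8, and 7 from 6.
- Aldehyde 23 comes from 22.
- An aryl vinyl ketone followed by enantioselective reduction would reach 5 only over two more steps. It would pass through a polymerisable enone whose two flanking sp2 groups are poorly differentiated, so the resolution is preferred.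

## Alternatives that were turned down

**Alternative 1: C8–C8' by borylative enyne cyclisation.**
- *Disconnection and key step.* The disconnection cuts C8–C8' and puts a boron atom on C9. In the forward sense the enyne ether A1 is treated with Pd(OAc)2, B2pin2 and methanol. A palladium hydride adds syn to the alkyne, the vinyl group inserts in a 5-exo mode, and the primary alkylpalladium is borylated to give A2.
- *In favour.* The assembly of A1 is very convergent. The C–C bond formation is catalytic. A trans C7/C8 relay is expected, the alkene geometry is defined, and the boronate is a latent C9 hydroxyl. No diazo compound is needed. On convergence and on the number of steps to a monocyclic core it is stronger than the chosen plan.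
- *Against.* A2 still lacks the ring that holds C7', and both C7' and C8' are unset.
  - Adding the C9 hydroxyl across the C7'=C8' styrene is a 5-endo process that needs cationic activation at C7'. Such closures deliver the exo aryl group, the wrong epimer here.
  - Stepwise oxygenation of C7' would need face control on an exocyclic alkene of a flexible monocycle, and it adds steps.
  - The 1-arylallyl ether in A1 can also ionise to a π-allyl complex once zerovalent palladium is present.
- *Comparison.* The chosen plan derives C7' and C8' from one syn addition to a rigid bicycle.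

**Alternative 2: C7–O by anodic quinone methide formation.**
- *Disconnection and key step.* The disconnection cuts C7–O in the last step. Two-electron anodic oxidation of the free 4-hydroxy-3-methoxybenzyl group of A3 gives a p-quinone methide at C7, which the C9' hydroxyl traps to give A4. One desilylation then remains.
- *In favour.* The logic is biomimetic and no chemical oxidant is used. The guaiacyl phenol stays unprotected. The exo outcome at C7 is favoured both kinetically and thermodynamically, so C7 needs no earlier control and no resolution. In protecting-group economy and in the brevity of the end game it is stronger.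
- *Against.* The key step closes the easy ring.
  - A3 is an all-cis 2,3,4-trisubstituted tetrahydrofuran that already holds C7', C8' and C8 and the whole side chain. Nothing in the key step helps to make it.
  - At the oxidation stage two further trialkoxyarenes, a benzylic alcohol and a primary alcohol are present. Phenoxyl coupling can compete.
  - A4 is itself a free guaiacyl phenol with a benzylic C–H bond and can be oxidised further.
- *Comparison.* This plan puts its least predictable step at the end, on the most valuable material. The chosen plan puts its risk at step 9, on a compound made from cheap materials, and spends it on the difficult ring.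

**Alternative 3: C7'–C8' by carbenoid C–H insertion.**
- *Disconnection and key step.* The disconnection cuts C7'–C8'. Rh2(OAc)4 converts the α-diazo lactone A5 into a carbenoid at C8' that inserts into a benzylic C–H bond of the C9–O–CH2Ar ether and gives the furofuranone A6.
- *In favour.* One step makes a C–C bond and both stereocentres at the correct oxidation level. Insertions of this kind are an established way to endo,exo-furofuranones. No hindered alkene has to be hydrogenated, so the hydrogenolysis risk disappears. In the reliability of the stereodefining step it is at least as strong as the chosen plan, probably stronger.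
- *Against.*
  - A5 is usually reached from an acyl cyclopropane lactone of the same type as 12, by opening with the benzylic alcohol and deacylative diazo transfer. The acyl group is discarded, two carbenoid steps are needed, and the route is longer.
  - The 4-silyloxy-3,5-dimethoxybenzyl ether is acid-labile.
  - The carbenoid has other exits: a 1,2-hydride shift from C8, oxonium ylide formation followed by a Stevens shift, and addition to the electron-rich arene.
- *Comparison.* The chosen plan keeps the acyl carbon as C7', so every atom of 12 reaches the target and only one carbenoid step is needed. The price is a less well charted stereodefining hydrogenation.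

Key step: step 9

Remark on the chemistry: the anomeric centre C9' of 16 is left undefined because it is destroyed in the next step. Diisopropyl D-tartrate [D-(−)-DIPT], 18, 19 and 22 are taken as commercial.

## Route

Step 1
Reactants: 1 vanillin
Product: 2 3-methoxy-4-(triisopropylsilyloxy)benzaldehyde
Conditions: TIPSCl, imidazole, DMF, rt
Reagents that add atoms: triisopropylsilyl chloride, CC(C)[Si](Cl)(C(C)C)C(C)C
Why: Standard silylation of a phenol; the bulky aryl silyl ether should survive Grignard addition, hydrides, carbonate bases, hydrogenation and brief Lewis acid at low temperature, and it falls to fluoride at the end.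

Step 2
Reactants: 2 3-methoxy-4-(triisopropylsilyloxy)benzaldehyde; 3 vinylmagnesium bromide
Product: 4 rac-1-[3-methoxy-4-(triisopropylsilyloxy)phenyl]prop-2-en-1-ol
Conditions: THF, −78 → 0 °C; aq. NH4Cl
Reagents that add atoms: none
Why: Grignard 1,2-addition to a non-enolisable aldehyde; C8 and C9 enter as the vinyl group and C7 is formed racemic.

Step 3
Reactants: 4 rac-1-[3-methoxy-4-(triisopropylsilyloxy)phenyl]prop-2-en-1-ol
Product: 5 (R)-1-[3-methoxy-4-(triisopropylsilyloxy)phenyl]prop-2-en-1-ol
Conditions: Ti(OiPr)4 (15 mol %), D-(−)-DIPT (20 mol %), t-BuOOH (0.6 equiv), 4 Å MS, CH2Cl2, −20 °C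
Reagents that add atoms: none
Why: Sharpless kinetic resolution of a secondary allylic alcohol; with the D-tartrate the (S)-enantiomer of an aryl vinyl carbinol is epoxidised faster, so running past half conversion should leave (R)-5, which is easily separated from the polar epoxy alcohol. This fixes C7, the only core centre not set by substrate control.

Step 4
Reactants: 6 acetosyringone
Product: 7 1-(4-benzyloxy-3,5-dimethoxyphenyl)ethanone
Conditions: BnBr, K2CO3, DMF, 60 °C
Reagents that add atoms: benzyl bromide, BrCc1ccccc1
Why: Williamson etherification of a flanked phenol, hence DMF and gentle heat; benzyl is chosen because it is lost in the hydrogenation of step 10 and so frees exactly one phenol.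

Step 5
Reactants: 7 1-(4-benzyloxy-3,5-dimethoxyphenyl)ethanone; 8 diethyl carbonate
Product: 9 ethyl 3-(4-benzyloxy-3,5-dimethoxyphenyl)-3-oxopropanoate
Conditions: NaH (2.5 equiv), THF, reflux; AcOH quench
Reagents that add atoms: none
Why: Crossed Claisen condensation of a methyl ketone enolate with a non-enolisable carbonate, driven by deprotonation of the β-keto ester formed.

Step 6
Reactants: 5 (R)-1-[3-methoxy-4-(triisopropylsilyloxy)phenyl]prop-2-en-1-ol; 9 ethyl 3-(4-benzyloxy-3,5-dimethoxyphenyl)-3-oxopropanoate
Product: 10 (R)-1-[3-methoxy-4-(triisopropylsilyloxy)phenyl]allyl 3-(4-benzyloxy-3,5-dimethoxyphenyl)-3-oxopropanoate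
Conditions: DMAP (30 mol %), 4 Å MS, toluene, 100 °C
Reagents that add atoms: none
Why: DMAP-catalysed transesterification of a β-keto ester, a reaction known for secondary and allylic alcohols; the sieves take up ethanol. Only the acyl–oxygen bond changes, so C7 keeps its configuration.

Step 7
Reactants: 10 (R)-1-[3-methoxy-4-(triisopropylsilyloxy)phenyl]allyl 3-(4-benzyloxy-3,5-dimethoxyphenyl)-3-oxopropanoate
Product: 11 (R)-1-[3-methoxy-4-(triisopropylsilyloxy)phenyl]allyl 3-(4-benzyloxy-3,5-dimethoxyphenyl)-2-diazo-3-oxopropanoate
Conditions: p-ABSA, Et3N, MeCN, 0 °C → rt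
Reagents that add atoms: 4-acetamidobenzenesulfonyl azide (p-ABSA), CC(=O)Nc1ccc(cc1)S(=O)(=O)N=[N+]=[N-]
Why: Regitz diazo transfer to an active methylene group; mild amine base leaves the ester, the silyl ether and C7 alone.

Step 8
Reactants: 11 (R)-1-[3-methoxy-4-(triisopropylsilyloxy)phenyl]allyl 3-(4-benzyloxy-3,5-dimethoxyphenyl)-2-diazo-3-oxopropanoate
Product: 12 (1S,4R,5R)-1-(4-benzyloxy-3,5-dimethoxybenzoyl)-4-[3-methoxy-4-(triisopropylsilyloxy)phenyl]-3-oxabicyclo[3.1.0]hexan-2-one (aryl on the face opposite to the cyclopropane CH2)
Conditions: Rh2(OAc)4 (1 mol %), CH2Cl2, 40 °C, slow addition of 11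
Reagents that add atoms: none
Why: Intramolecular cyclopropanation of an allyl α-diazo-β-keto ester at dirhodium tetraacetate forms C8'–C8 and C8'–C9, with the cis ring fusion imposed by geometry. In the favoured transition state the C7 aryl group points away from the incoming vinyl CH2 and from the metal-bound aroyl group, so (R)-C7 should set C8 (R) and C8' (S) with the aryl group exo.

Step 9
Reactants: 12 (1S,4R,5R)-1-(4-benzyloxy-3,5-dimethoxybenzoyl)-4-[3-methoxy-4-(triisopropylsilyloxy)phenyl]-3-oxabicyclo[3.1.0]hexan-2-one
Product: 14 (3R,3aS)-6-(4-benzyloxy-3,5-dimethoxyphenyl)-3-[3-methoxy-4-(triisopropylsilyloxy)phenyl]-3a,4-dihydro-1H,3H-furo[3,4-c]furan-1-one (C7'=C8' enol ether fused to the lactone), via iodomethyl lactone enolate 13 (not isolated)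
Conditions: Bu4NI (20 mol %), MeCN, 80 °C
Reagents that add atoms: none
Why: This is a nucleophile-catalysed Cloke–Wilson rearrangement; the closest known reaction type is the halide- or amine-catalysed ring expansion of 1-acylcyclopropane-1-carboxylates to 4,5-dihydrofuran-3-carboxylates, applied here to a lactone-fused member of that class. Iodide adds to C9 in an SN2 homoconjugate addition, the C9–C8' bond breaks and the delocalised β-keto lactone enolate 13 is the leaving group. C9 is preferred to C8 because it is the only primary cyclopropane carbon and because the C8'–C9 bond stands almost parallel to the π* orbital of the ring-locked lactone carbonyl, whereas C8'–C8 lies in the lactone plane and gets no such activation. The ketone oxygen of 13 then displaces iodide in a 5-exo-tet closure through its in-plane lone pair, which makes O–C9, closes the dihydrofuran ring and returns the catalyst. Closure through carbon only gives 12 back and closure through the lactone carbonyl oxygen would give a strained bridged ketene acetal, so under these reversible conditions the material should drain into 14, helped by loss of cyclopropane strain and by aryl/enol ether/lactone conjugation. Bu4N+ is the counter-ion because a chelating cation would hold the enolate in its U form with the ketone oxygen turned away from C9. No stereocentre is created, and C7 and C8 take no part in bond breaking and keep their configuration. The chemoselectivity that must hold is attack at C9 rather than at the benzylic lactone carbon C7; primary against secondary carbon and strain release secure it, and the low iodide loading supports it.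

Step 10
Reactants: 14 (3R,3aS)-6-(4-benzyloxy-3,5-dimethoxyphenyl)-3-[3-methoxy-4-(triisopropylsilyloxy)phenyl]-3a,4-dihydro-1H,3H-furo[3,4-c]furan-1-one
Product: 15 (3R,3aS,6S,6aR)-6-(4-hydroxy-3,5-dimethoxyphenyl)-3-[3-methoxy-4-(triisopropylsilyloxy)phenyl]tetrahydro-1H,3H-furo[3,4-c]furan-1-one (guaiacyl exo, syringyl endo)
Conditions: H2 (5 bar), 10% Pd/C, EtOAc–EtOH, rt, stopped at full conversion
Reagents that add atoms: none
Why: Heterogeneous syn hydrogenation of a β-alkoxyacrylate-type alkene together with benzyl ether hydrogenolysis. Both hydrogens must arrive on the face that carries H8, the only one that leads to a cis-fused bicyclo[3.3.0]octane, so H8' and H7' end cis to H8 and the syringyl group is pushed into the endo position. A neutral solvent and close monitoring are meant to spare the benzylic C7–O and C7'–O bonds.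

Step 11
Reactants: 15 (3R,3aS,6S,6aR)-6-(4-hydroxy-3,5-dimethoxyphenyl)-3-[3-methoxy-4-(triisopropylsilyloxy)phenyl]tetrahydro-1H,3H-furo[3,4-c]furan-1-one
Product: 16 the corresponding lactol, (3R,3aS,6S,6aR)-6-(4-hydroxy-3,5-dimethoxyphenyl)-3-[3-methoxy-4-(triisopropylsilyloxy)phenyl]tetrahydro-1H,3H-furo[3,4-c]furan-1-ol (mixture at C9')
Conditions: i-Bu2AlH (2.5 equiv), CH2Cl2, −78 °C; aq. potassium sodium tartrate
Reagents that add atoms: none
Why: Partial reduction of a γ-lactone; the first equivalent is consumed by the phenol and the aluminium hemiacetal is stable at −78 °C, so the reduction should stop at the lactol.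

Step 12
Reactants: 16 lactol
Product: 17 4-{(1S,3aS,4R,6aS)-4-[3-methoxy-4-(triisopropylsilyloxy)phenyl]tetrahydro-1H,3H-furo[3,4-c]furan-1-yl}-2,6-dimethoxyphenol (7R,8S,8'S,7'S; guaiacyl exo, syringyl endo)
Conditions: Et3SiH (4 equiv), BF3·OEt2 (2 equiv), CH2Cl2, −78 → −40 °C; cold aq. NaHCO3
Reagents that add atoms: none
Why: Ionic reduction of a lactol through its cyclic oxocarbenium ion; the hemiacetal ionises far faster than the benzylic dialkyl ethers at this temperature and no stereocentre arises at C9'. The cold basic quench protects the kinetic C7' centre.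

Step 13
Reactants: 18 (S)-4-benzyl-2-oxazolidinone; 19 bromoacetyl bromide
Product: 20 (S)-4-benzyl-3-(2-bromoacetyl)oxazolidin-2-one
Conditions: n-BuLi, THF, −78 °C; then 19, −78 → 0 °C
Reagents that add atoms: none
Why: N-acylation of the metalated auxiliary; the acyl bromide reacts much faster than the alkyl bromide.

Step 14
Reactants: 17 furofuran phenol; 20 (S)-4-benzyl-3-(2-bromoacetyl)oxazolidin-2-one
Product: 21 (S)-4-benzyl-3-{2-[4-((1S,3aS,4R,6aS)-4-[3-methoxy-4-(triisopropylsilyloxy)phenyl]tetrahydro-1H,3H-furo[3,4-c]furan-1-yl)-2,6-dimethoxyphenoxy]acetyl}oxazolidin-2-one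
Conditions: K2CO3, Bu4NI (cat.), MeCN, rt → 40 °C
Reagents that add atoms: none
Why: Williamson etherification at an α-bromo imide, a very fast SN2 site that should outrun attack at the imide carbonyl. Carbonate in an aprotic solvent leaves the aryl silyl ether and the core stereocentres untouched.

Step 15
Reactants: 22 syringaldehyde
Product: 23 3,5-dimethoxy-4-(triisopropylsilyloxy)benzaldehyde
Conditions: TIPSCl, imidazole, DMAP (cat.), DMF, 40 °C
Reagents that add atoms: triisopropylsilyl chloride, CC(C)[Si](Cl)(C(C)C)C(C)C
Why: Silylation of a flanked phenol; the same silyl group as on the guaiacyl ring allows one final deprotection.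

Step 16
Reactants: 21 aryloxyacetyl imide; 23 3,5-dimethoxy-4-(triisopropylsilyloxy)benzaldehyde
Product: 25 (S)-4-benzyl-3-[(2S,3R)-2-aryloxy-3-hydroxy-3-(3,5-dimethoxy-4-triisopropylsilyloxyphenyl)propanoyl]oxazolidin-2-one (aryloxy = the furofuran-substituted 2,6-dimethoxyphenoxy group of 21), via Z boron enolate 24 (not isolated)
Conditions: Bu2BOTf, i-Pr2NEt, CH2Cl2, −78 → 0 °C; 23, −78 → 0 °C; pH 7 buffer, MeOH, H2O2, 0 °C
Reagents that add atoms: none
Why: Evans syn glycolate aldol; soft enolisation gives the Z boron enolate 24, which reacts through a closed chair transition state on the face away from the benzyl group of the (S)-auxiliary. This should give the 2S,3R syn adduct, the future 8''R,7''R pair. Control comes from the reagent, and the distant core cannot create a mismatch.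

Step 17
Reactants: 25 aldol adduct
Product: 26 bis(triisopropylsilyl) ether of the target, (7''R,8''R)-1,3-diol
Conditions: LiBH4, MeOH (1 equiv), THF, 0 °C
Reagents that add atoms: none
Why: Reductive cleavage of the N-acyl oxazolidinone turns the imide carbonyl into C9''H2OH and releases the auxiliary. Ethers, silyl ethers and all stereocentres are inert to borohydride.

Step 18
Reactants: 26 bis(triisopropylsilyl) ether of the target
Product: 27 target CNP0317965.1 (7R,8S,8'S,7'S,7''R,8''R)
Conditions: Bu4NF (2.2 equiv), AcOH (2.5 equiv), THF, 0 °C
Reagents that add atoms: none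
Why: Fluoride cleavage of both aryl silyl ethers. The acetic acid buffer keeps phenoxide concentration low, so quinone methide formation at C7 or C7'' should not start.

## Compound list

1 | vanillin | COc1cc(C=O)ccc1O | starting material
2 | 3-methoxy-4-(triisopropylsilyloxy)benzaldehyde | COc1cc(C=O)ccc1O[Si](C(C)C)(C(C)C)C(C)C | intermediate
3 | vinylmagnesium bromide | C=C[Mg]Br | starting material
4 | rac-1-[3-methoxy-4-(triisopropylsilyloxy)phenyl]prop-2-en-1-ol | C=CC(O)c1ccc(O[Si](C(C)C)(C(C)C)C(C)C)c(OC)c1 | intermediate
5 | (R)-1-[3-methoxy-4-(triisopropylsilyloxy)phenyl]prop-2-en-1-ol | C=C[C@@H](O)c1ccc(O[Si](C(C)C)(C(C)C)C(C)C)c(OC)c1 | intermediate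
6 | acetosyringone | COc1cc(C(C)=O)cc(OC)c1O | starting material
7 | 1-(4-benzyloxy-3,5-dimethoxyphenyl)ethanone | COc1cc(C(C)=O)cc(OC)c1OCc1ccccc1 | intermediate
8 | diethyl carbonate | CCOC(=O)OCC | starting material
9 | ethyl 3-(4-benzyloxy-3,5-dimethoxyphenyl)-3-oxopropanoate | CCOC(=O)CC(=O)c1cc(OC)c(OCc2ccccc2)c(OC)c1 | intermediate
10 | (R)-1-[3-methoxy-4-(triisopropylsilyloxy)phenyl]allyl 3-(4-benzyloxy-3,5-dimethoxyphenyl)-3-oxopropanoate | C=C[C@@H](OC(=O)CC(=O)c1cc(OC)c(OCc2ccccc2)c(OC)c1)c1ccc(O[Si](C(C)C)(C(C)C)C(C)C)c(OC)c1 | intermediate
11 | (R)-1-[3-methoxy-4-(triisopropylsilyloxy)phenyl]allyl 3-(4-benzyloxy-3,5-dimethoxyphenyl)-2-diazo-3-oxopropanoate | C=C[C@@H](OC(=O)C(=[N+]=[N-])C(=O)c1cc(OC)c(OCc2ccccc2)c(OC)c1)c1ccc(O[Si](C(C)C)(C(C)C)C(C)C)c(OC)c1 | intermediate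
12 | (1S,4R,5R)-1-(4-benzyloxy-3,5-dimethoxybenzoyl)-4-[3-methoxy-4-(triisopropylsilyloxy)phenyl]-3-oxabicyclo[3.1.0]hexan-2-one | COc1cc([C@@H]2OC(=O)[C@@]3(C(=O)c4cc(OC)c(OCc5ccccc5)c(OC)c4)C[C@@H]23)ccc1O[Si](C(C)C)(C(C)C)C(C)C | intermediate
13 | tetrabutylammonium enolate of (4R,5R)-3-(4-benzyloxy-3,5-dimethoxybenzoyl)-4-(iodomethyl)-5-[3-methoxy-4-(triisopropylsilyloxy)phenyl]oxolan-2-one (delocalised, geometry not fixed) | COc1cc([C@@H]2OC(=O)C(=C([O-])c3cc(OC)c(OCc4ccccc4)c(OC)c3)[C@H]2CI)ccc1O[Si](C(C)C)(C(C)C)C(C)C.CCCC[N+](CCCC)(CCCC)CCCC | intermediate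
14 | (3R,3aS)-6-(4-benzyloxy-3,5-dimethoxyphenyl)-3-[3-methoxy-4-(triisopropylsilyloxy)phenyl]-3a,4-dihydro-1H,3H-furo[3,4-c]furan-1-one | COc1cc([C@@H]2OC(=O)C3=C(c4cc(OC)c(OCc5ccccc5)c(OC)c4)OC[C@@H]23)ccc1O[Si](C(C)C)(C(C)C)C(C)C | intermediate
15 | (3R,3aS,6S,6aR)-6-(4-hydroxy-3,5-dimethoxyphenyl)-3-[3-methoxy-4-(triisopropylsilyloxy)phenyl]tetrahydro-1H,3H-furo[3,4-c]furan-1-one | COc1cc([C@@H]2OC(=O)[C@@H]3[C@H]2CO[C@@H]3c2cc(OC)c(O)c(OC)c2)ccc1O[Si](C(C)C)(C(C)C)C(C)C | intermediate
16 | lactol of 15 (mixture at C9') | COc1cc([C@@H]2OC(O)[C@@H]3[C@H]2CO[C@@H]3c2cc(OC)c(O)c(OC)c2)ccc1O[Si](C(C)C)(C(C)C)C(C)C | intermediate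
17 | 4-{(1S,3aS,4R,6aS)-4-[3-methoxy-4-(triisopropylsilyloxy)phenyl]tetrahydro-1H,3H-furo[3,4-c]furan-1-yl}-2,6-dimethoxyphenol | COc1cc([C@@H]2OC[C@@H]3[C@H]2CO[C@@H]3c2cc(OC)c(O)c(OC)c2)ccc1O[Si](C(C)C)(C(C)C)C(C)C | intermediate
18 | (S)-4-benzyl-2-oxazolidinone | O=C1N[C@@H](Cc2ccccc2)CO1 | starting material
19 | bromoacetyl bromide | BrCC(=O)Br | starting material
20 | (S)-4-benzyl-3-(2-bromoacetyl)oxazolidin-2-one | O=C(CBr)N1C(=O)OC[C@@H]1Cc1ccccc1 | intermediate
21 | aryloxyacetyl imide from 17 and 20 | COc1cc([C@@H]2OC[C@@H]3[C@H]2CO[C@@H]3c2cc(OC)c(OCC(=O)N3C(=O)OC[C@@H]3Cc3ccccc3)c(OC)c2)ccc1O[Si](C(C)C)(C(C)C)C(C)C | intermediate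
22 | syringaldehyde | COc1cc(C=O)cc(OC)c1O | starting material
23 | 3,5-dimethoxy-4-(triisopropylsilyloxy)benzaldehyde | COc1cc(C=O)cc(OC)c1O[Si](C(C)C)(C(C)C)C(C)C | intermediate
24 | Z dibutylboron enolate of 21 | COc1cc([C@@H]2OC[C@@H]3[C@H]2CO[C@@H]3c2cc(OC)c(O/C=C(\OB(CCCC)CCCC)N3C(=O)OC[C@@H]3Cc3ccccc3)c(OC)c2)ccc1O[Si](C(C)C)(C(C)C)C(C)C | intermediate
25 | (2S,3R) syn aldol adduct on the (S)-auxiliary | COc1cc([C@@H]2OC[C@@H]3[C@H]2CO[C@@H]3c2cc(OC)c(O[C@H](C(=O)N3C(=O)OC[C@@H]3Cc3ccccc3)[C@H](O)c3cc(OC)c(O[Si](C(C)C)(C(C)C)C(C)C)c(OC)c3)c(OC)c2)ccc1O[Si](C(C)C)(C(C)C)C(C)C | intermediate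
26 | bis(triisopropylsilyl) ether of the target | COc1cc([C@@H]2OC[C@@H]3[C@H]2CO[C@@H]3c2cc(OC)c(O[C@H](CO)[C@H](O)c3cc(OC)c(O[Si](C(C)C)(C(C)C)C(C)C)c(OC)c3)c(OC)c2)ccc1O[Si](C(C)C)(C(C)C)C(C)C | intermediate
27 | CNP0317965.1 | COc1cc([C@@H]2OC[C@@H]3[C@H]2CO[C@@H]3c2cc(OC)c(O[C@H](CO)[C@H](O)c3cc(OC)c(O)c(OC)c3)c(OC)c2)ccc1O | target

## Step count and least certain steps

Total step count: 18. Longest linear sequence: 14 steps (1, 2, 3, 6, 7, 8, 9, 10, 11, 12, 14, 16, 17, 18).

**Step 9 (key step).**
- *What may go wrong.* Turnover may stall or be diverted. Opening by free iodide may need temperatures at which substitution at the benzylic lactone carbon C7, followed by decarboxylation, becomes competitive. The enolate may also return to the cyclopropane through carbon faster than it closes through oxygen, because the closure builds a bicyclo[3.3.0]octene with the alkene at the ring fusion.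
- *Fallback.* It sets out from 12 and changes both the nucleophile and the bond that closes the ring. Acid-catalysed homoconjugate addition of water at C9 (TsOH·H2O cat., aqueous dioxane, 60 °C) should give the hydroxymethyl keto lactone F1. F1 adds to its own aryl ketone to give the fused cyclic hemiketal F2. This unstrained closure should outrun acyl migration to the primary hydroxyl. Dehydration with pyridinium tosylate and 4 Å MS in warm toluene comes back to the route at 14.
- *Basis.* The ring oxygen then stems from water, and C7'–O is formed instead of O–C9. Both operations are known chemistry: solvolytic opening of doubly activated cyclopropanes and cyclodehydration of γ-hydroxy β-keto esters.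

**Step 10.**
- *What may go wrong.* Saturation of the tetrasubstituted push–pull alkene may be slow. The exo guaiacyl group lies on the face that must meet the catalyst, which slows it further. During that time hydrogenolysis of the benzylic C–O bonds at C7 and C7' can set in.
- *Fallback.* It sets out from 14 and separates the two tasks. Conjugate reduction with Ni2B generated from NiCl2·6H2O and NaBH4 (MeOH–THF, 0 °C) is a hydride-type method for enoates and alkylidene lactones that leaves benzyl ethers and benzylic ethers alone. It should give the saturated benzyl ether F3, with hydride delivery to C7' from the H8 face and protonation of C8' to the only accessible cis fusion. A short hydrogenolysis (H2, 1 bar, Pd/C, EtOAc) then comes back to the route at 15.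

**Step 8.**
- *What may go wrong.* Exo/endo selectivity may be poor, because a terminal vinyl group exerts little allylic strain and the acceptor/acceptor carbene reacts through an early transition state. Side reactions of that carbene may also occur.
- *Fallback.* It sets out from 10, skips the diazo compound and comes back at 12. The method is oxidative radical cyclisation with Mn(OAc)3·2H2O (2.2 equiv) and Cu(OAc)2·H2O (cat.) in AcOH at 60 °C. Trivalent manganese generates the C8' radical, which closes 5-exo on C8 through a transition state with the aryl group pseudo-equatorial. The primary C9 radical is then oxidised and captured by C8'. This radical–polar sequence is known for 1-arylallyl acetoacetates and makes no new isolable compound.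

**Step 12.**
- *What may go wrong.* Lewis-acid ionisation of the endo benzylic ether may lead to epimerisation at C7' towards the exo,exo series, or to reductive opening of that ether.
- *Fallback.* It sets out from 15 and avoids Lewis acid altogether.
  1. Re-benzylation (BnBr, K2CO3, DMF) gives the benzyl ether F3.
  2. LiAlH4 in THF at 0 °C gives the diol F4.
  3. MsCl and Et3N in CH2Cl2 (−20 °C → rt) give the primary mesylate F5, which the C7 hydroxyl displaces in a 5-exo-tet closure to the benzyl-protected furofuran F6.
  4. Mild hydrogenolysis (H2, 1 bar, Pd/C, EtOAc) comes back to the route at 17.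
- *Note.* If part of the material closed through ionisation at C7, the exo guaiacyl group would still result.

**Step 6.**
- *What may go wrong.* At 100 °C the electron-rich 1-arylallyl ester may undergo Carroll rearrangement with loss of CO2, or ionise at C7 with erosion of enantiopurity.
- *Fallback.* It sets out from 9 and 5 and works at or below room temperature. Saponification of 9 (aq. KOH, EtOH, rt, cold acidification) gives the β-keto acid F7. Steglich esterification with 5 (DCC, DMAP cat., CH2Cl2, 0 °C) comes back to the route at 10.

## Further compounds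

F1 | step 9 | (4S,5R)-3-(4-benzyloxy-3,5-dimethoxybenzoyl)-4-(hydroxymethyl)-5-[3-methoxy-4-(triisopropylsilyloxy)phenyl]oxolan-2-one (C8' enolisable, undefined) | COc1cc([C@@H]2OC(=O)C(C(=O)c3cc(OC)c(OCc4ccccc4)c(OC)c3)[C@H]2CO)ccc1O[Si](C(C)C)(C(C)C)C(C)C
F2 | step 9 | cis-fused cyclic hemiketal of F1 (C7' undefined) | COc1cc([C@@H]2OC(=O)[C@@H]3[C@H]2COC3(O)c2cc(OC)c(OCc3ccccc3)c(OC)c2)ccc1O[Si](C(C)C)(C(C)C)C(C)C
F3 | step 10 | (3R,3aS,6S,6aR)-6-(4-benzyloxy-3,5-dimethoxyphenyl)-3-[3-methoxy-4-(triisopropylsilyloxy)phenyl]tetrahydro-1H,3H-furo[3,4-c]furan-1-one | COc1cc([C@@H]2OC(=O)[C@@H]3[C@H]2CO[C@@H]3c2cc(OC)c(OCc3ccccc3)c(OC)c2)ccc1O[Si](C(C)C)(C(C)C)C(C)C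
F0 | step 8 | none | none
F4 | step 12 | diol from F3: all-cis tetrahydrofuran with C9'H2OH on C8' and (R)-aryl(hydroxy)methyl (C7) on C8 | COc1cc([C@H](O)[C@@H]2CO[C@H](c3cc(OC)c(OCc4ccccc4)c(OC)c3)[C@@H]2CO)ccc1O[Si](C(C)C)(C(C)C)C(C)C
F5 | step 12 | primary (C9') methanesulfonate of F4 | COc1cc([C@H](O)[C@@H]2CO[C@H](c3cc(OC)c(OCc4ccccc4)c(OC)c3)[C@@H]2COS(C)(=O)=O)ccc1O[Si](C(C)C)(C(C)C)C(C)C
F6 | step 12 | benzyl ether of 17 | COc1cc([C@@H]2OC[C@@H]3[C@H]2CO[C@@H]3c2cc(OC)c(OCc3ccccc3)c(OC)c2)ccc1O[Si](C(C)C)(C(C)C)C(C)C
F7 | step 6 | 3-(4-benzyloxy-3,5-dimethoxyphenyl)-3-oxopropanoic acid | COc1cc(C(=O)CC(=O)O)cc(OC)c1OCc1ccccc1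
A1 | alternative 1 | (R)-1-(4-benzyloxy-3-methoxyphenyl)allyl 3-[4-(tert-butyldimethylsilyloxy)-3,5-dimethoxyphenyl]prop-2-yn-1-yl ether | C=C[C@@H](OCC#Cc1cc(OC)c(O[Si](C)(C)C(C)(C)C)c(OC)c1)c1ccc(OCc2ccccc2)c(OC)c1
A2 | alternative 1 | 2,3-trans 2-(4-benzyloxy-3-methoxyphenyl)-3-(pinacolborylmethyl)-4-(arylmethylidene)tetrahydrofuran, alkene aryl group cis to C9' | COc1cc([C@@H]2OC/C(=C\c3cc(OC)c(O[Si](C)(C)C(C)(C)C)c(OC)c3)[C@H]2CB2OC(C)(C)C(C)(C)O2)ccc1OCc1ccccc1
A3 | alternative 2 | all-cis 2-aryl-3-(hydroxymethyl)-4-(4-hydroxy-3-methoxybenzyl)tetrahydrofuran carrying the full side chain, terminal phenol as triisopropylsilyl ether | COc1cc(C[C@@H]2CO[C@H](c3cc(OC)c(O[C@H](CO)[C@H](O)c4cc(OC)c(O[Si](C(C)C)(C(C)C)C(C)C)c(OC)c4)c(OC)c3)[C@@H]2CO)ccc1O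
A4 | alternative 2 | target with the side-chain phenol as triisopropylsilyl ether | COc1cc([C@@H]2OC[C@@H]3[C@H]2CO[C@@H]3c2cc(OC)c(O[C@H](CO)[C@H](O)c3cc(OC)c(O[Si](C(C)C)(C(C)C)C(C)C)c(OC)c3)c(OC)c2)ccc1O
A5 | alternative 3 | 4,5-trans 3-diazo-5-(4-benzyloxy-3-methoxyphenyl)-4-{[4-(tert-butyldimethylsilyloxy)-3,5-dimethoxybenzyloxy]methyl}oxolan-2-one | COc1cc([C@@H]2OC(=O)C(=[N+]=[N-])[C@H]2COCc2cc(OC)c(O[Si](C)(C)C(C)(C)C)c(OC)c2)ccc1OCc1ccccc1
A6 | alternative 3 | endo,exo-diaryl furofuranone, lactone carbonyl at C9' | COc1cc([C@@H]2OC(=O)[C@@H]3[C@H]2CO[C@@H]3c2cc(OC)c(O[Si](C)(C)C(C)(C)C)c(OC)c2)ccc1OCc1ccccc1
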